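**Plan**
- Retrosynthesis first cuts the two depside C(=O)–O(aryl) bonds: ring C acyl to O4 of ring B, then ring B acyl to O4 of ring A. Rings A and C both trace back to methyl 2,4-dihydroxy-3,6-dimethylbenzoate.
- Ring B (C1 acyl carbon, C2 OMe, C3 Me, C4 O-acyl, C5 Me, C6 Me) loses its C1 carboxyl and is then cut at C2–C3, C4–C5 and C1–C2.
- The enabling feature is the O–C2, Me–C3, O–C4 array, which is a ketene carbonyl joined to MeC≡C–OSi. The C5(Me)=C6(Me)–C1H2 unit is the remainder of 2,3-dimethylcyclobutenone.
- Forward, the cyclobutenone and the siloxypropyne close ring B as a phenol with free C2–OH and silylated C4–O. Methylation, bromination and carboxylation at the single C–H then give the ring B acid.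
- The chain is joined A + B first, then B + C after desilylation, and one hydrogenolysis frees the acid and both phenols.
- Ring B is the only ring built. The target has no stereocentre and no stereogenic double bond, so no stereocontrol is needed.

Key step: step 4

Assumption: ring A carries the free CO2H, ring B is the central ring and ring C is the terminal dihydroxy ring. Each ring is numbered from its acyl-bearing carbon as C1.

Step 1
Reactants: 1 but-2-yne; 2 trichloroacetyl chloride
Product: 4 4,4-dichloro-2,3-dimethylcyclobut-2-en-1-one, via dichloroketene 3 (not isolated)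
Conditions: Zn–Cu couple, Et2O/DME, slow addition of 2, rt to 35 °C
Reagents that add atoms: none
Why: In this ketene–alkyne (2+2) cycloaddition, zinc dechlorinates 2 to dichloroketene, which adds across the symmetrical alkyne without any regiochemical question, while DME binds ZnCl2 and so holds back the allylic chloride shift of the product.

Step 2
Reactants: 4 4,4-dichloro-2,3-dimethylcyclobut-2-en-1-one
Product: 5 2,3-dimethylcyclobut-2-en-1-one
Conditions: Zn dust, AcOH, TMEDA, EtOH, 0 °C to rt
Reagents that add atoms: none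
Why: Zinc reductively dechlorinates the α,α-dichloro ketone through two zinc enolates that AcOH protonates, and the TMEDA-buffered medium is the standard protection against over-reduction and ring opening of cyclobutenones.

Step 3
Reactants: 6 ethyl acetate
Product: 9 1-(triisopropylsilyloxy)prop-1-yne, via 1,1-dibromopropan-2-one lithium enolate 7 (not isolated), via lithium prop-1-yn-1-olate 8 (not isolated)
Conditions: CH2Br2, lithium 2,2,6,6-tetramethylpiperidide, THF, −78 °C, then 6; LiN(SiMe3)2; n-BuLi, −78 °C to rt; TIPSCl, −78 °C to rt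
Reagents that add atoms: dibromomethane, BrCBr; triisopropylsilyl chloride, CC(C)[Si](Cl)(C(C)C)C(C)C
Why: In this Kowalski ynolate synthesis, LiCHBr2 acylation gives enolate 7, Br–Li exchange triggers a carbenoid 1,2-methyl shift to ynolate 8, and the bulky silyl chloride traps 8 on oxygen and not on carbon.

Step 4
Reactants: 5 2,3-dimethylcyclobut-2-en-1-one; 9 1-(triisopropylsilyloxy)prop-1-yne
Product: 14 2,4,5-trimethyl-3-(triisopropylsilyloxy)phenol, via vinylketene 10 (not isolated), via 4-alkenylcyclobutenone 11 (not isolated), via dienylketene 12 (not isolated), via cyclohexadienone 13 (not isolated)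
Conditions: toluene, sealed tube, 80 °C then 110 °C
Reagents that add atoms: none
Why: This is a Danheiser benzannulation of the kind known for cyclobutenones and siloxyalkynes, in which heat opens 5 by 4π-electrocyclic cleavage of its C(=O)–CH2 bond to vinylketene 10. Alkyne 9, made nucleophilic at its methyl-bearing carbon by the oxygen lone pair, adds to the ketene C=C in a (2+2) cycloaddition that bonds the methyl-bearing carbon to the ketene carbonyl carbon (ring B C2–C3) and the silyloxy-bearing carbon to the methyl-substituted ketene carbon (C4–C5), giving 11. A second 4π opening of 11 gives dienylketene 12, and a thermal disrotatory 6π-electrocyclic closure between its terminal CH2 and the ketene carbon (C1–C2) closes ring B, the only ring that is kept, as dienone 13; enolisation to 14 makes the sequence irreversible. No stereocentre is present in 14, since the quaternary carbon of 11 is racemic and vanishes on ring opening. The one selectivity needed is the orientation of the (2+2) step, and the donor polarisation of 9 secures it, so the alkyne methyl ends between the two oxygens, the ketene oxygen appears as free OH at C2 and the alkyne oxygen as OTIPS at C4. The TIPS group should keep 9 intact at these temperatures, and all three methyl groups arrive in place with C1 left as the only aromatic C–H.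

Step 5
Reactants: 14 2,4,5-trimethyl-3-(triisopropylsilyloxy)phenol
Product: 15 (3-methoxy-2,5,6-trimethylphenoxy)triisopropylsilane
Conditions: MeI, K2CO3, acetone, reflux
Reagents that add atoms: iodomethane, CI
Why: This Williamson ether synthesis acts on the only free phenol, and the meta-placed silyl ether, shielded by two ortho methyl groups, can neither migrate nor be cleaved under these mild anhydrous conditions.

Step 6
Reactants: 15 (3-methoxy-2,5,6-trimethylphenoxy)triisopropylsilane
Product: 16 (4-bromo-3-methoxy-2,5,6-trimethylphenoxy)triisopropylsilane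
Conditions: NBS, MeCN, 0 °C, dark
Reagents that add atoms: N-bromosuccinimide, O=C1CCC(=O)N1Br
Why: Electrophilic aromatic bromination has a single open ring position, activated ortho by OMe and para by OTIPS, and the polar solvent, low temperature and exclusion of light favour the ionic pathway over benzylic radical bromination.

Step 7
Reactants: 16 (4-bromo-3-methoxy-2,5,6-trimethylphenoxy)triisopropylsilane
Product: 18 2-methoxy-3,5,6-trimethyl-4-(triisopropylsilyloxy)benzoic acid, via aryllithium 17 (not isolated)
Conditions: n-BuLi, THF, −78 °C; CO2 (g); 1 M HCl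
Reagents that add atoms: carbon dioxide, O=C=O
Why: Halogen–lithium exchange followed by carboxylation places the C1 carboxyl carbon exactly at the brominated site, and at −78 °C the exchange is faster than lateral lithiation or attack on silicon.

Step 8
Reactants: 19 methyl 2,4-dihydroxy-3,6-dimethylbenzoate
Product: 20 2,4-dihydroxy-3,6-dimethylbenzoic acid
Conditions: conc. H2SO4, 0 °C to rt; ice-water
Reagents that add atoms: water, O
Why: Acid hydrolysis by the acylium (AAC1) mechanism suits electron-rich, doubly ortho-substituted benzoates, and it avoids the hot alkali that would decarboxylate this resorcylic acid.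

Step 9
Reactants: 20 2,4-dihydroxy-3,6-dimethylbenzoic acid
Product: 21 benzyl 2,4-dihydroxy-3,6-dimethylbenzoate
Conditions: BnBr, KHCO3, DMF, rt
Reagents that add atoms: benzyl bromide, BrCc1ccccc1
Why: This is an SN2 alkylation of the carboxylate, because hydrogen carbonate deprotonates only the acid and leaves both phenols unalkylated.

Step 10
Reactants: 18 2-methoxy-3,5,6-trimethyl-4-(triisopropylsilyloxy)benzoic acid; 21 benzyl 2,4-dihydroxy-3,6-dimethylbenzoate
Product: 23 benzyl 2-hydroxy-4-{[2-methoxy-3,5,6-trimethyl-4-(triisopropylsilyloxy)benzoyl]oxy}-3,6-dimethylbenzoate, via mixed trifluoroacetic anhydride 22 (not isolated)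
Conditions: (CF3CO)2O, toluene, rt
Reagents that add atoms: none
Why: In this mixed-anhydride depside esterification, the electron-rich hindered acid ionises readily towards its acylium ion, and only the 4-OH of 21 is acylated because the 2-OH is hydrogen-bonded to the ester and flanked on both sides.

Step 11
Reactants: 23 benzyl 2-hydroxy-4-{[2-methoxy-3,5,6-trimethyl-4-(triisopropylsilyloxy)benzoyl]oxy}-3,6-dimethylbenzoate
Product: 24 benzyl 2-methoxy-4-{[2-methoxy-3,5,6-trimethyl-4-(triisopropylsilyloxy)benzoyl]oxy}-3,6-dimethylbenzoate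
Conditions: MeI, K2CO3, DMF, rt
Reagents that add atoms: iodomethane, CI
Why: Williamson methylation acts on the only free hydroxyl, and the depside carbonyl, shielded by two ortho substituents, and the doubly flanked TIPS ether should both resist dry carbonate.

Step 12
Reactants: 24 benzyl 2-methoxy-4-{[2-methoxy-3,5,6-trimethyl-4-(triisopropylsilyloxy)benzoyl]oxy}-3,6-dimethylbenzoate
Product: 25 benzyl 4-[(4-hydroxy-2-methoxy-3,5,6-trimethylbenzoyl)oxy]-2-methoxy-3,6-dimethylbenzoate
Conditions: Bu4NF, AcOH, THF, 0 °C to rt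
Reagents that add atoms: none
Why: Fluoride cleaves the aryl silyl ether, driven by Si–F bond formation and the good phenoxide leaving group, and the AcOH buffer protonates that phenoxide at once so that it cannot transesterify a depside bond.

Step 13
Reactants: 19 methyl 2,4-dihydroxy-3,6-dimethylbenzoate
Product: 26 methyl 2,4-bis(benzyloxy)-3,6-dimethylbenzoate
Conditions: BnBr (excess), K2CO3, DMF, 60 °C
Reagents that add atoms: benzyl bromide, BrCc1ccccc1
Why: This is a double Williamson benzylation, in which excess halide and warming in DMF also bring the hydrogen-bonded 2-OH to reaction.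

Step 14
Reactants: 26 methyl 2,4-bis(benzyloxy)-3,6-dimethylbenzoate
Product: 27 2,4-bis(benzyloxy)-3,6-dimethylbenzoic acid
Conditions: KOH, DMSO/H2O, 90 °C; 1 M HCl, 0 °C
Reagents that add atoms: potassium hydroxide, [K+].[OH-]
Why: Poorly solvated hydroxide in aqueous DMSO saponifies the hindered methyl ester, and with both phenols capped as benzyl ethers the acid is no longer prone to decarboxylation.

Step 15
Reactants: 25 benzyl 4-[(4-hydroxy-2-methoxy-3,5,6-trimethylbenzoyl)oxy]-2-methoxy-3,6-dimethylbenzoate; 27 2,4-bis(benzyloxy)-3,6-dimethylbenzoic acid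
Product: 29 benzyl 4-({4-[(2,4-bis(benzyloxy)-3,6-dimethylbenzoyl)oxy]-2-methoxy-3,5,6-trimethylbenzoyl}oxy)-2-methoxy-3,6-dimethylbenzoate, via mixed trifluoroacetic anhydride 28 (not isolated)
Conditions: (CF3CO)2O, toluene, rt to 40 °C
Reagents that add atoms: none
Why: In this mixed-anhydride depside esterification, the linear acylium-like electrophile from the dialkoxybenzoic acid is the activation mode of choice for joining a doubly ortho-substituted acid to a doubly ortho-substituted phenol, and 25 offers only one hydroxyl.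

Step 16
Reactants: 29 benzyl 4-({4-[(2,4-bis(benzyloxy)-3,6-dimethylbenzoyl)oxy]-2-methoxy-3,5,6-trimethylbenzoyl}oxy)-2-methoxy-3,6-dimethylbenzoate
Product: 30 4-({4-[(2,4-dihydroxy-3,6-dimethylbenzoyl)oxy]-2-methoxy-3,5,6-trimethylbenzoyl}oxy)-2-methoxy-3,6-dimethylbenzoic acid (target)
Conditions: H2 (1 atm), 10% Pd/C, EtOAc, rt
Reagents that add atoms: none
Why: Catalytic hydrogenolysis removes the benzyl ester and both benzyl ethers in one neutral operation that leaves the aryl esters and methyl ethers untouched.

**Compound list**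
1 | but-2-yne | CC#CC | starting material
2 | trichloroacetyl chloride | ClC(Cl)(Cl)C(=O)Cl | starting material
3 | dichloroketene | ClC(Cl)=C=O | intermediate
4 | 4,4-dichloro-2,3-dimethylcyclobut-2-en-1-one | CC1=C(C)C(Cl)(Cl)C1=O | intermediate
5 | 2,3-dimethylcyclobut-2-en-1-one | CC1=C(C)C(=O)C1 | intermediate
6 | ethyl acetate | CCOC(C)=O | starting material
7 | 1,1-dibromopropan-2-one lithium enolate | CC([O-])=C(Br)Br.[Li+] | intermediate
8 | lithium prop-1-yn-1-olate | CC#C[O-].[Li+] | intermediate
9 | 1-(triisopropylsilyloxy)prop-1-yne | CC#CO[Si](C(C)C)(C(C)C)C(C)C | intermediate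
10 | 2,3-dimethylbuta-1,3-dien-1-one (vinylketene) | CC(=C)C(C)=C=O | intermediate
11 | 2,4-dimethyl-4-(prop-1-en-2-yl)-3-(triisopropylsilyloxy)cyclobut-2-en-1-one (racemic 4-alkenylcyclobutenone) | CC1=C(O[Si](C(C)C)(C(C)C)C(C)C)C(C)(C(C)=C)C1=O | intermediate
12 | (3E)-2,4,5-trimethyl-3-(triisopropylsilyloxy)hexa-1,3,5-trien-1-one (dienylketene) | CC(=C=O)/C(O[Si](C(C)C)(C(C)C)C(C)C)=C(C)\C(C)=C | intermediate
13 | 2,4,5-trimethyl-3-(triisopropylsilyloxy)cyclohexa-2,4-dien-1-one (cyclohexadienone) | CC1=C(C)C(O[Si](C(C)C)(C(C)C)C(C)C)=C(C)C(=O)C1 | intermediate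
14 | 2,4,5-trimethyl-3-(triisopropylsilyloxy)phenol | Cc1cc(O)c(C)c(O[Si](C(C)C)(C(C)C)C(C)C)c1C | intermediate
15 | (3-methoxy-2,5,6-trimethylphenoxy)triisopropylsilane | COc1cc(C)c(C)c(O[Si](C(C)C)(C(C)C)C(C)C)c1C | intermediate
16 | (4-bromo-3-methoxy-2,5,6-trimethylphenoxy)triisopropylsilane | COc1c(Br)c(C)c(C)c(O[Si](C(C)C)(C(C)C)C(C)C)c1C | intermediate
17 | [2-methoxy-3,5,6-trimethyl-4-(triisopropylsilyloxy)phenyl]lithium (aryllithium) | COc1c([Li])c(C)c(C)c(O[Si](C(C)C)(C(C)C)C(C)C)c1C | intermediate
18 | 2-methoxy-3,5,6-trimethyl-4-(triisopropylsilyloxy)benzoic acid | COc1c(C(=O)O)c(C)c(C)c(O[Si](C(C)C)(C(C)C)C(C)C)c1C | intermediate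
19 | methyl 2,4-dihydroxy-3,6-dimethylbenzoate | COC(=O)c1c(C)cc(O)c(C)c1O | starting material
20 | 2,4-dihydroxy-3,6-dimethylbenzoic acid | OC(=O)c1c(C)cc(O)c(C)c1O | intermediate
21 | benzyl 2,4-dihydroxy-3,6-dimethylbenzoate | O=C(OCc1ccccc1)c1c(C)cc(O)c(C)c1O | intermediate
22 | 2-methoxy-3,5,6-trimethyl-4-(triisopropylsilyloxy)benzoic trifluoroacetic anhydride | COc1c(C(=O)OC(=O)C(F)(F)F)c(C)c(C)c(O[Si](C(C)C)(C(C)C)C(C)C)c1C | intermediate
23 | benzyl 2-hydroxy-4-{[2-methoxy-3,5,6-trimethyl-4-(triisopropylsilyloxy)benzoyl]oxy}-3,6-dimethylbenzoate | COc1c(C(=O)Oc2cc(C)c(C(=O)OCc3ccccc3)c(O)c2C)c(C)c(C)c(O[Si](C(C)C)(C(C)C)C(C)C)c1C | intermediate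
24 | benzyl 2-methoxy-4-{[2-methoxy-3,5,6-trimethyl-4-(triisopropylsilyloxy)benzoyl]oxy}-3,6-dimethylbenzoate | COc1c(C(=O)Oc2cc(C)c(C(=O)OCc3ccccc3)c(OC)c2C)c(C)c(C)c(O[Si](C(C)C)(C(C)C)C(C)C)c1C | intermediate
25 | benzyl 4-[(4-hydroxy-2-methoxy-3,5,6-trimethylbenzoyl)oxy]-2-methoxy-3,6-dimethylbenzoate | COc1c(C(=O)Oc2cc(C)c(C(=O)OCc3ccccc3)c(OC)c2C)c(C)c(C)c(O)c1C | intermediate
26 | methyl 2,4-bis(benzyloxy)-3,6-dimethylbenzoate | COC(=O)c1c(C)cc(OCc2ccccc2)c(C)c1OCc1ccccc1 | intermediate
27 | 2,4-bis(benzyloxy)-3,6-dimethylbenzoic acid | OC(=O)c1c(C)cc(OCc2ccccc2)c(C)c1OCc1ccccc1 | intermediate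
28 | 2,4-bis(benzyloxy)-3,6-dimethylbenzoic trifluoroacetic anhydride | O=C(OC(=O)C(F)(F)F)c1c(C)cc(OCc2ccccc2)c(C)c1OCc1ccccc1 | intermediate
29 | benzyl 4-({4-[(2,4-bis(benzyloxy)-3,6-dimethylbenzoyl)oxy]-2-methoxy-3,5,6-trimethylbenzoyl}oxy)-2-methoxy-3,6-dimethylbenzoate | COc1c(C(=O)Oc2cc(C)c(C(=O)OCc3ccccc3)c(OC)c2C)c(C)c(C)c(OC(=O)c2c(C)cc(OCc3ccccc3)c(C)c2OCc2ccccc2)c1C | intermediate
30 | 4-({4-[(2,4-dihydroxy-3,6-dimethylbenzoyl)oxy]-2-methoxy-3,5,6-trimethylbenzoyl}oxy)-2-methoxy-3,6-dimethylbenzoic acid | COc1c(C)c(OC(=O)c2c(C)c(C)c(OC(=O)c3c(C)cc(O)c(C)c3O)c(C)c2OC)cc(C)c1C(=O)O | target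

Total step count: 16
Longest linear sequence: 11 steps (1, 2, 4, 5, 6, 7, 10, 11, 12, 15, 16)

**Steps most likely to fail**

Step 4. The volatile cyclobutenone may be lost on heating. The vinylketene may dimerise faster than the alkyne captures it, or the cascade may stall before the 6π closure.
- The fallback produces the same vinylketene at room temperature by a photochemical Wolff rearrangement, the second-generation form of this benzannulation. It sets out from 9 and comes back at 14.
- Purchased 2-methylpent-1-en-3-one F1 is deprotonated at its CH2 group with LiN(SiMe3)2 and acylated with 2,2,2-trifluoroethyl trifluoroacetate, giving 1,1,1-trifluoro-3,5-dimethylhex-5-ene-2,4-dione F2.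
- F2 is used crude. Detrifluoroacetylative diazo transfer with MsN3, Et3N and water in MeCN should convert it into 2-diazo-4-methylpent-4-en-3-one F3.
- Irradiation of F3 at 254 nm in CH2Cl2 in the presence of 9 expels nitrogen with migration of the isopropenyl group. This enters the cascade at 10.
- A short period of heating in toluene then carries 11, 12 and 13 through to 14.

Step 15. O-acylation may be slow because both partners carry two ortho substituents. Decay of the mixed anhydride or acid-induced loss of the ortho benzyl ether could then overtake ester formation.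
- The fallback replaces the crowded acyl donor by a planar ketene. It sets out from 20 and 25 and comes back at 30.
- Acid 20 is condensed with acetone in TFA/(CF3CO)2O to give 7-hydroxy-2,2,5,8-tetramethyl-4H-1,3-benzodioxin-4-one F4.
- F4 is benzylated with BnBr and K2CO3 to give 7-(benzyloxy)-2,2,5,8-tetramethyl-4H-1,3-benzodioxin-4-one F5.
- Irradiation of F5 at 300 nm in CH2Cl2 with 25 extrudes acetone and gives 3-(benzyloxy)-2,5-dimethyl-6-(oxomethylidene)cyclohexa-2,4-dien-1-one F6.
- The sp-hybridised carbon of F6 is open to the hindered phenol. Trapping should give benzyl 4-({4-[(4-(benzyloxy)-2-hydroxy-3,6-dimethylbenzoyl)oxy]-2-methoxy-3,5,6-trimethylbenzoyl}oxy)-2-methoxy-3,6-dimethylbenzoate F7.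
- Hydrogenolysis of F7 under the conditions of step 16 gives 30.

Step 11. Alkylation of the hydrogen-bonded, doubly flanked hydroxyl may be incomplete. Base-induced cleavage of the depside ester or the silyl ether could also occur and be followed by over-methylation.
- The fallback installs the ring A methyl ether before any depside bond exists. It sets out from 19, replaces steps 8 to 11 and comes back at 24.
- Selective benzylation of the free 4-OH of 19 (one equivalent of BnBr, K2CO3, acetone) gives methyl 4-(benzyloxy)-2-hydroxy-3,6-dimethylbenzoate F8.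
- MeI and K2CO3 in DMF convert F8 into methyl 4-(benzyloxy)-2-methoxy-3,6-dimethylbenzoate F9.
- KOH in aqueous DMSO then gives 4-(benzyloxy)-2-methoxy-3,6-dimethylbenzoic acid F10.
- Hydrogenolysis over Pd/C gives 4-hydroxy-2-methoxy-3,6-dimethylbenzoic acid F11.
- BnBr with KHCO3 in DMF gives benzyl 4-hydroxy-2-methoxy-3,6-dimethylbenzoate F12.
- F12 is coupled with 18 through mixed anhydride 22 under the conditions of step 10 and gives 24 directly.

**Further compounds**
F1 | step 4 | 2-methylpent-1-en-3-one (purchased) | CCC(=O)C(C)=C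
F2 | step 4 | 1,1,1-trifluoro-3,5-dimethylhex-5-ene-2,4-dione (racemic, enolisable) | C=C(C)C(=O)C(C)C(=O)C(F)(F)F
F3 | step 4 | 2-diazo-4-methylpent-4-en-3-one | CC(=[N+]=[N-])C(=O)C(C)=C
F4 | step 15 | 7-hydroxy-2,2,5,8-tetramethyl-4H-1,3-benzodioxin-4-one | CC1(C)OC(=O)c2c(C)cc(O)c(C)c2O1
F5 | step 15 | 7-(benzyloxy)-2,2,5,8-tetramethyl-4H-1,3-benzodioxin-4-one | CC1(C)OC(=O)c2c(C)cc(OCc3ccccc3)c(C)c2O1
F6 | step 15 | 3-(benzyloxy)-2,5-dimethyl-6-(oxomethylidene)cyclohexa-2,4-dien-1-one | O=C=C1C(C)=CC(OCc2ccccc2)=C(C)C1=O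
F7 | step 15 | benzyl 4-({4-[(4-(benzyloxy)-2-hydroxy-3,6-dimethylbenzoyl)oxy]-2-methoxy-3,5,6-trimethylbenzoyl}oxy)-2-methoxy-3,6-dimethylbenzoate | COc1c(C(=O)Oc2cc(C)c(C(=O)OCc3ccccc3)c(OC)c2C)c(C)c(C)c(OC(=O)c2c(C)cc(OCc3ccccc3)c(C)c2O)c1C
F8 | step 11 | methyl 4-(benzyloxy)-2-hydroxy-3,6-dimethylbenzoate | COC(=O)c1c(C)cc(OCc2ccccc2)c(C)c1O
F9 | step 11 | methyl 4-(benzyloxy)-2-methoxy-3,6-dimethylbenzoate | COC(=O)c1c(C)cc(OCc2ccccc2)c(C)c1OC
F10 | step 11 | 4-(benzyloxy)-2-methoxy-3,6-dimethylbenzoic acid | OC(=O)c1c(C)cc(OCc2ccccc2)c(C)c1OC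
F11 | step 11 | 4-hydroxy-2-methoxy-3,6-dimethylbenzoic acid | OC(=O)c1c(C)cc(O)c(C)c1OC
F12 | step 11 | benzyl 4-hydroxy-2-methoxy-3,6-dimethylbenzoate | O=C(OCc1ccccc1)c1c(C)cc(O)c(C)c1OC
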